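**Plan**

The quinone ring is numbered Q1 (C–indole A), Q2 (C–OMe), Q3 (C=O), Q4 (C–indole B), Q5 (C–OMe), Q6 (C=O). Retrosynthesis returns the quinone to its hydroquinone with both N–H masked, then cuts Q5–Q6 and re-forms Q3–Q6, so that the six-membered ring becomes a 4-alkenyl-4-hydroxycyclobutenone.
The enabling feature is this fully substituted ring itself: Q6–Q1–Q2–Q3 is a squarate four-carbon unit that already carries indole A and one methoxy group, and Q4–Q5 is a β-methoxyvinyl unit that carries indole B and the other methoxy group.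
Further cuts: Q3–Q4 (vinyllithium + cyclobutenedione), Q1–C3 of indole A (3-lithioindole + dimethyl squarate), and C2–C3 of indole A (Madelung).
Forward order: pyrrole ring of indole A (step 2), indole A–squarate bond (step 5), Q3–Q4 bond (step 9), six-membered ring by Q5–Q6 closure (step 10), then N-deprotection and oxidation.
Stereochemistry: the target has no stereocentre; the racemic carbinol carbon of the cyclobutenone and the Z geometry of its enol ether both vanish on aromatisation.

Key step: step 10

Assumption: the crowded quinone–indole A axis is treated as configurationally undefined, and hydroquinones 23 and 24 are handled under argon. SEM = 2-(trimethylsilyl)ethoxymethyl, Boc = tert-butoxycarbonyl.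

**Route**

Step 1
Reactants: 1 2,2-dimethylbut-3-enoic acid; 2 o-toluidine (2-methylaniline)
Product: 4 N-(2-methylphenyl)-2,2-dimethylbut-3-enamide, via acid chloride 3 (not isolated)
Conditions: (COCl)2, DMF (cat.), CH2Cl2, 0 °C to rt; then 2, Et3N, CH2Cl2, 0 °C to rt
Reagents that add atoms: none
Why: Acid chloride formation followed by N-acylation of the aniline (Schotten–Baumann-type amide formation) should be clean because the quaternary α-carbon can neither enolise nor form a ketene.

Step 2
Reactants: 4 N-(2-methylphenyl)-2,2-dimethylbut-3-enamide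
Product: 5 2-(2-methylbut-3-en-2-yl)-1H-indole
Conditions: n-BuLi (3 equiv), THF, 0 °C to rt; H2O
Reagents that add atoms: none
Why: Madelung indole synthesis in its organolithium form: deprotonation at N–H and at the benzylic methyl, attack of the benzylic carbanion on the non-enolisable amide carbonyl and loss of LiOH should give the 2-tert-alkylindole, the isolated terminal alkene being inert to n-BuLi.

Step 3
Reactants: 5 2-(2-methylbut-3-en-2-yl)-1H-indole
Product: 6 2-(2-methylbut-3-en-2-yl)-1-SEM-indole
Conditions: NaH, DMF, 0 °C; SEMCl, 0 °C to rt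
Reagents that add atoms: 2-(trimethylsilyl)ethoxymethyl chloride (SEMCl), C[Si](C)(C)CCOCCl
Why: N-alkylation of the sodium indolide with a small, reactive chloromethyl ether should proceed despite the neighbouring quaternary carbon and gives a group that survives the organolithium steps.

Step 4
Reactants: 6 2-(2-methylbut-3-en-2-yl)-1-SEM-indole
Product: 7 3-bromo-2-(2-methylbut-3-en-2-yl)-1-SEM-indole
Conditions: NBS, THF, −78 to 0 °C, dark
Reagents that add atoms: N-bromosuccinimide, O=C1CCC(=O)N1Br
Why: Electrophilic aromatic bromination at C3, the only free and by far the most nucleophilic position of the N-alkylindole, should outrun any reaction of the monosubstituted alkene.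

Step 5
Reactants: 7 3-bromo-2-(2-methylbut-3-en-2-yl)-1-SEM-indole; 8 dimethyl squarate
Product: 11 3-methoxy-4-[2-(2-methylbut-3-en-2-yl)-1-SEM-indol-3-yl]cyclobut-3-ene-1,2-dione, via 3-lithioindole 9 (not isolated), via hydroxycyclobutenone adduct 10 (not isolated)
Conditions: t-BuLi (2 equiv), THF, −78 °C; 8, THF, −78 °C; aq. NH4Cl; then conc. HCl (cat.), CH2Cl2, rt
Reagents that add atoms: none
Why: Bromine–lithium exchange gives a 3-lithioindole that cannot migrate (C2 is blocked), 1,2-addition to the unhindered, wide-angled squarate carbonyl forms the crowded indole–Q1 bond, and acid-catalysed ionisation of the indolyl carbinol with hydrolysis of the resulting oxocarbenium ion (loss of methanol) is the standard squarate-to-semisquarate sequence.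

Step 6
Reactants: 12 indole-3-carboxaldehyde
Product: 13 tert-butyl 3-formyl-1H-indole-1-carboxylate
Conditions: Boc2O, DMAP (cat.), MeCN, rt
Reagents that add atoms: di-tert-butyl dicarbonate, CC(C)(C)OC(=O)OC(=O)OC(C)(C)C
Why: DMAP-catalysed N-acylation gives a carbamate that lowers the nucleophilicity of the indole ring for step 8 and comes off together with SEM in step 11.

Step 7
Reactants: 13 tert-butyl 3-formyl-1H-indole-1-carboxylate; 14 (methoxymethyl)triphenylphosphonium chloride
Product: 16 tert-butyl 3-(2-methoxyethenyl)-1H-indole-1-carboxylate (E/Z mixture), via methoxymethylene ylide 15 (not isolated)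
Conditions: 14, NaN(SiMe3)2, THF, 0 °C; then 13, −78 °C to rt
Reagents that add atoms: none
Why: Wittig olefination with the methoxymethylene ylide, formed with a non-nucleophilic amide base that spares the carbamate, supplies Q5 with its methoxy group; both alkene isomers converge in step 8.

Step 8
Reactants: 16 tert-butyl 3-(2-methoxyethenyl)-1H-indole-1-carboxylate
Product: 18 tert-butyl 3-[(Z)-1-bromo-2-methoxyethenyl]-1H-indole-1-carboxylate (Br cis to OMe), via vicinal dibromide 17 (not isolated)
Conditions: Br2, CH2Cl2, −78 °C; then Et3N, −78 °C to rt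
Reagents that add atoms: bromine, BrBr
Why: Bromine addition to an enol ether followed by amine-induced dehydrobromination (loss of the α-alkoxy bromide through the oxocarbenium ion and of the indolylic proton) is the standard entry to β-bromo enol ethers, and the isomer with the large indolyl group trans to methoxy should predominate; its geometry is to be confirmed by NOE and any E isomer removed.

Step 9
Reactants: 18 tert-butyl 3-[(Z)-1-bromo-2-methoxyethenyl]-1H-indole-1-carboxylate; 11 3-methoxy-4-[2-(2-methylbut-3-en-2-yl)-1-SEM-indol-3-yl]cyclobut-3-ene-1,2-dione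
Product: 20 racemic 4-hydroxy-3-methoxy-4-[(Z)-2-methoxy-1-(1-Boc-indol-3-yl)ethenyl]-2-[2-(2-methylbut-3-en-2-yl)-1-SEM-indol-3-yl]cyclobut-2-en-1-one, via vinyllithium 19 (not isolated)
Conditions: t-BuLi (2 equiv), THF–Et2O, −78 °C; then 11, −78 °C; aq. NH4Cl
Reagents that add atoms: none
Why: Bromine–lithium exchange with retention gives the vinyllithium with lithium cis to methoxy (chelated and not prone to anti-elimination), which should add 1,2 to the ketone carbonyl next to the methoxy-bearing carbon, the one outside the vinylogous ester and remote from the twisted 2-tert-alkylindole; the carbinol centre forms racemic and is destroyed in step 10, and the acid-sensitive product is purified on Et3N-deactivated silica.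

Step 10
Reactants: 20 racemic 4-hydroxy-3-methoxy-4-[(Z)-2-methoxy-1-(1-Boc-indol-3-yl)ethenyl]-2-[2-(2-methylbut-3-en-2-yl)-1-SEM-indol-3-yl]cyclobut-2-en-1-one
Product: 23 2,5-dimethoxy-3-(1-Boc-indol-3-yl)-6-[2-(2-methylbut-3-en-2-yl)-1-SEM-indol-3-yl]benzene-1,4-diol, via dienylketene 21 (not isolated), via cyclohexadienone 22 (not isolated)
Conditions: toluene (degassed), 110 °C, Ar
Reagents that add atoms: none
Why: Heating opens the cyclobutenone by conrotatory 4π electrocyclic cleavage of the Q3–Q6 bond, and the donor hydroxyl at Q3 rotates outward, so the methoxyvinyl arm lies cis to the ketene in dienylketene 21. A 6π electrocyclisation then joins ketene carbon Q6 to enol-ether carbon Q5 and closes the six-membered carbocycle as cyclohexadienone 22, which enolises to the aromatic hydroquinone 23; the closest known reaction type is the Moore rearrangement of 4-alkenyl-4-hydroxycyclobutenones. The ketene terminus carries no in-plane substituent, so the inward-pointing Z-methoxy group at Q5 should not block closure, and Q5 is the only carbon that can reach Q6 through a six-membered ring (C2 of indole B would need a seven-membered one). No stereocentre is created, since the racemic carbinol carbon and the sp3 carbon Q5 of 22 both become aromatic. The selectivity needed is the sense of ring opening, secured by the strong outward preference of hydroxyl, and the para placing of the two indoles, already fixed by the site of addition in step 9. The toluene temperature leaves the N-Boc group in place, and degassing keeps the electron-rich hydroquinone reduced.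

Step 11
Reactants: 23 2,5-dimethoxy-3-(1-Boc-indol-3-yl)-6-[2-(2-methylbut-3-en-2-yl)-1-SEM-indol-3-yl]benzene-1,4-diol
Product: 24 3-(1H-indol-3-yl)-2,5-dimethoxy-6-[2-(2-methylbut-3-en-2-yl)-1H-indol-3-yl]benzene-1,4-diol
Conditions: Bu4NF (1 M in THF), THF, 65 °C, Ar
Reagents that add atoms: none
Why: Fluoride attack at silicon fragments the SEM group (Me3SiF, ethylene, then formaldehyde from the hemiaminal) and hot Bu4NF also cleaves N-Boc indoles; the step is run at the hydroquinone level so that no base-sensitive methoxyquinone is exposed, the aryl methyl ethers and the tert-prenyl group being inert.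

Step 12
Reactants: 24 3-(1H-indol-3-yl)-2,5-dimethoxy-6-[2-(2-methylbut-3-en-2-yl)-1H-indol-3-yl]benzene-1,4-diol
Product: 25 2-(1H-indol-3-yl)-3,6-dimethoxy-5-[2-(2-methylbut-3-en-2-yl)-1H-indol-3-yl]cyclohexa-2,5-diene-1,4-dione (target)
Conditions: Ag2O, Na2SO4, CH2Cl2, rt
Reagents that add atoms: none
Why: Ag2O is a mild two-electron oxidant for electron-rich hydroquinones (hydroquinone-to-quinone oxidation) and should leave the free indoles and the alkene untouched.

**Compound list**

1 | 2,2-dimethylbut-3-enoic acid | C=CC(C)(C)C(=O)O | starting material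
2 | o-toluidine | Cc1ccccc1N | starting material
3 | 2,2-dimethylbut-3-enoyl chloride | C=CC(C)(C)C(=O)Cl | intermediate
4 | N-(2-methylphenyl)-2,2-dimethylbut-3-enamide | C=CC(C)(C)C(=O)Nc1ccccc1C | intermediate
5 | 2-(2-methylbut-3-en-2-yl)-1H-indole | C=CC(C)(C)c1cc2ccccc2[nH]1 | intermediate
6 | 2-(2-methylbut-3-en-2-yl)-1-{[2-(trimethylsilyl)ethoxy]methyl}-1H-indole | C=CC(C)(C)c1cc2ccccc2n1COCC[Si](C)(C)C | intermediate
7 | 3-bromo-2-(2-methylbut-3-en-2-yl)-1-{[2-(trimethylsilyl)ethoxy]methyl}-1H-indole | C=CC(C)(C)c1c(Br)c2ccccc2n1COCC[Si](C)(C)C | intermediate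
8 | dimethyl squarate (3,4-dimethoxycyclobut-3-ene-1,2-dione) | COC1=C(OC)C(=O)C1=O | starting material
9 | 3-lithio-2-(2-methylbut-3-en-2-yl)-1-SEM-indole | [Li]c1c(C(C)(C)C=C)n(COCC[Si](C)(C)C)c2ccccc12 | intermediate
10 | racemic 4-hydroxy-2,3-dimethoxy-4-[2-(2-methylbut-3-en-2-yl)-1-SEM-indol-3-yl]cyclobut-2-en-1-one | COC1=C(OC)C(O)(c2c(C(C)(C)C=C)n(COCC[Si](C)(C)C)c3ccccc23)C1=O | intermediate
11 | 3-methoxy-4-[2-(2-methylbut-3-en-2-yl)-1-SEM-indol-3-yl]cyclobut-3-ene-1,2-dione | COC1=C(c2c(C(C)(C)C=C)n(COCC[Si](C)(C)C)c3ccccc23)C(=O)C1=O | intermediate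
12 | indole-3-carboxaldehyde | O=Cc1c[nH]c2ccccc12 | starting material
13 | tert-butyl 3-formyl-1H-indole-1-carboxylate | O=Cc1cn(C(=O)OC(C)(C)C)c2ccccc12 | intermediate
14 | (methoxymethyl)triphenylphosphonium chloride | COC[P+](c1ccccc1)(c1ccccc1)c1ccccc1.[Cl-] | starting material
15 | (methoxymethylene)triphenylphosphorane | COC=P(c1ccccc1)(c1ccccc1)c1ccccc1 | intermediate
16 | tert-butyl 3-(2-methoxyethenyl)-1H-indole-1-carboxylate (E/Z mixture) | COC=Cc1cn(C(=O)OC(C)(C)C)c2ccccc12 | intermediate
17 | tert-butyl 3-(1,2-dibromo-2-methoxyethyl)-1H-indole-1-carboxylate (diastereomer mixture) | COC(Br)C(Br)c1cn(C(=O)OC(C)(C)C)c2ccccc12 | intermediate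
18 | tert-butyl 3-[(Z)-1-bromo-2-methoxyethenyl]-1H-indole-1-carboxylate | CO/C=C(\Br)c1cn(C(=O)OC(C)(C)C)c2ccccc12 | intermediate
19 | tert-butyl 3-[(E)-1-lithio-2-methoxyethenyl]-1H-indole-1-carboxylate (Li cis to OMe) | CO/C=C(\[Li])c1cn(C(=O)OC(C)(C)C)c2ccccc12 | intermediate
20 | racemic 4-hydroxy-3-methoxy-4-[(Z)-2-methoxy-1-(1-Boc-indol-3-yl)ethenyl]-2-[2-(2-methylbut-3-en-2-yl)-1-SEM-indol-3-yl]cyclobut-2-en-1-one | O=C1C(c2c(C(C)(C)C=C)n(COCC[Si](C)(C)C)c3ccccc23)=C(OC)C1(O)/C(c1cn(C(=O)OC(C)(C)C)c2ccccc12)=C\OC | intermediate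
21 | dienylketene: 4-hydroxy-3,6-dimethoxy-5-(1-Boc-indol-3-yl)-2-[2-(2-methylbut-3-en-2-yl)-1-SEM-indol-3-yl]hexa-1,3,5-trien-1-one (ketene and alkenyl arms cis) | O=C=C(c1c(C(C)(C)C=C)n(COCC[Si](C)(C)C)c2ccccc12)/C(OC)=C(O)\C(c1cn(C(=O)OC(C)(C)C)c2ccccc12)=C/OC | intermediate
22 | racemic 4-hydroxy-3,6-dimethoxy-5-(1-Boc-indol-3-yl)-2-[2-(2-methylbut-3-en-2-yl)-1-SEM-indol-3-yl]cyclohexa-2,4-dien-1-one | O=C1C(c2c(C(C)(C)C=C)n(COCC[Si](C)(C)C)c3ccccc23)=C(OC)C(O)=C(c2cn(C(=O)OC(C)(C)C)c3ccccc23)C1OC | intermediate
23 | 2,5-dimethoxy-3-(1-Boc-indol-3-yl)-6-[2-(2-methylbut-3-en-2-yl)-1-SEM-indol-3-yl]benzene-1,4-diol | C=CC(C)(C)c1n(COCC[Si](C)(C)C)c2ccccc2c1-c1c(O)c(OC)c(-c2cn(C(=O)OC(C)(C)C)c3ccccc23)c(O)c1OC | intermediate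
24 | 3-(1H-indol-3-yl)-2,5-dimethoxy-6-[2-(2-methylbut-3-en-2-yl)-1H-indol-3-yl]benzene-1,4-diol | C=CC(C)(C)c1[nH]c2ccccc2c1-c1c(O)c(OC)c(-c2c[nH]c3ccccc23)c(O)c1OC | intermediate
25 | 2-(1H-indol-3-yl)-3,6-dimethoxy-5-[2-(2-methylbut-3-en-2-yl)-1H-indol-3-yl]cyclohexa-2,5-diene-1,4-dione | C=CC(C)(C)c1[nH]c2ccccc2c1C1=C(OC)C(=O)C(c2c[nH]c3ccccc23)=C(OC)C1=O | target

**Step count**

Total steps: 12. Longest linear sequence: 9 (steps 1–5 and 9–12); steps 6–8 form the three-step branch that joins at step 9.

**Steps most likely to fail**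

Step 9. The organolithium may be consumed before it adds: the lithium reagents can attack the carbamate carbonyl of indole B (acyl transfer), and the vinyllithium is slow to add to a dione screened by the 2-tert-alkylindole. The fallback changes the nitrogen substituent after the bromination, where the carbamate has done its work. It sets out from 18. NaOMe (cat.) in MeOH at rt removes the carbamate to give (Z)-3-(1-bromo-2-methoxyethenyl)-1H-indole F1. NaH and SEMCl in DMF give (Z)-3-(1-bromo-2-methoxyethenyl)-1-SEM-indole F2. t-BuLi at −78 °C then gives the carbamate-free vinyllithium F3, which is added to 11 to give the bis-SEM cyclobutenone F4. Heating in degassed toluene as in step 10 should give the bis-SEM hydroquinone F5, and Bu4NF in THF at 65 °C removes both SEM groups to return to the route at 24.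

Step 8. Bromine may also attack the indole ring, or hydrogen bromide may be lost in the wrong direction or with poor control of alkene geometry. The fallback fixes the position of bromine before the double bond is re-formed. It sets out from 16: NBS in MeOH at −20 °C adds bromine at the indolyl carbon and traps the oxocarbenium ion as the dimethyl acetal, giving tert-butyl 3-(1-bromo-2,2-dimethoxyethyl)-1H-indole-1-carboxylate F6. Me3SiOTf with i-Pr2NEt in CH2Cl2 at −20 °C (acetal-to-enol-ether elimination of methanol, which can only remove the indolylic proton) then returns to the route at 18.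

Step 11. Cleavage at the crowded nitrogen of indole A may stall at the N-hydroxymethyl stage, and traces of oxygen may oxidise the hydroquinone dianion in hot basic fluoride, after which methoxy groups are lost. The fallback removes the protecting groups on an air- and base-stable arene. It sets out from 23: MeI and K2CO3 in acetone give the tetramethyl ether 1,2,4,5-tetramethoxy-3-(1-Boc-indol-3-yl)-6-[2-(2-methylbut-3-en-2-yl)-1-SEM-indol-3-yl]benzene F7. Bu4NF in DMF at 80 °C, now without exclusion of air, gives the bis-N–H tetramethoxybenzene F8. Oxidative demethylation with (NH4)2Ce(NO3)6 in MeCN–H2O at 0 °C returns to the route at 25; either para pair of methoxy groups gives the same quinone because of the substitution pattern.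

**Further compounds**

F1 | step 9 | (Z)-3-(1-bromo-2-methoxyethenyl)-1H-indole | CO/C=C(\Br)c1c[nH]c2ccccc12
F2 | step 9 | (Z)-3-(1-bromo-2-methoxyethenyl)-1-{[2-(trimethylsilyl)ethoxy]methyl}-1H-indole | CO/C=C(\Br)c1cn(COCC[Si](C)(C)C)c2ccccc12
F3 | step 9 | (E)-3-(1-lithio-2-methoxyethenyl)-1-SEM-indole (Li cis to OMe) | CO/C=C(\[Li])c1cn(COCC[Si](C)(C)C)c2ccccc12
F4 | step 9 | racemic 4-hydroxy-3-methoxy-4-[(Z)-2-methoxy-1-(1-SEM-indol-3-yl)ethenyl]-2-[2-(2-methylbut-3-en-2-yl)-1-SEM-indol-3-yl]cyclobut-2-en-1-one | O=C1C(c2c(C(C)(C)C=C)n(COCC[Si](C)(C)C)c3ccccc23)=C(OC)C1(O)/C(c1cn(COCC[Si](C)(C)C)c2ccccc12)=C\OC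
F5 | step 9 | 2,5-dimethoxy-3-(1-SEM-indol-3-yl)-6-[2-(2-methylbut-3-en-2-yl)-1-SEM-indol-3-yl]benzene-1,4-diol | C=CC(C)(C)c1n(COCC[Si](C)(C)C)c2ccccc2c1-c1c(O)c(OC)c(-c2cn(COCC[Si](C)(C)C)c3ccccc23)c(O)c1OC
F6 | step 8 | racemic tert-butyl 3-(1-bromo-2,2-dimethoxyethyl)-1H-indole-1-carboxylate | COC(OC)C(Br)c1cn(C(=O)OC(C)(C)C)c2ccccc12
F7 | step 11 | 1,2,4,5-tetramethoxy-3-(1-Boc-indol-3-yl)-6-[2-(2-methylbut-3-en-2-yl)-1-SEM-indol-3-yl]benzene | C=CC(C)(C)c1n(COCC[Si](C)(C)C)c2ccccc2c1-c1c(OC)c(OC)c(-c2cn(C(=O)OC(C)(C)C)c3ccccc23)c(OC)c1OC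
F8 | step 11 | 3-(2,3,5,6-tetramethoxy-4-(1H-indol-3-yl)phenyl)-2-(2-methylbut-3-en-2-yl)-1H-indole | C=CC(C)(C)c1[nH]c2ccccc2c1-c1c(OC)c(OC)c(-c2c[nH]c3ccccc23)c(OC)c1OC
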